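The runs are simulated with constants of no real substance; noise was put on by code.

In a one-step world, where the single-handed catalyst takes the left-handed substrate and nothing else happens, each fraction of the charge that becomes left-handed product opens the same fraction as a gap between right-handed and left-handed substrate.

| flask | left-handed substrate | right-handed substrate | partner | protic impurity | catalyst | remark | time |
|---|---|---|---|---|---|---|---|
| midnight | 20 mM | 20 mM | 40 mM | 6 mM | 11 µM | run made earlier |  |
| noon | 20 mM | 20 mM | 40 mM | 6 mM | 16 µM | run made earlier |  |
| flask | 20 mM | 20 mM | 40.0 mM | 6.00 mM | 22 µM |  | 6.0 min |

- midnight (time / min: right-handed substrate / %, left-handed substrate / %, left-handed product / %): 0.417: 48.7, 48.9, 2.3; 1.33: 49.2, 48.0, 2.9; 2.50: 47.7, 45.1, 4.3; 4.00: 47.7, 42.7, 7.8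
- noon (time / min: right-handed substrate / %, left-handed substrate / %, left-handed product / %): 0.833: 50.0, 49.1, 2.2; 2.00: 48.9, 44.1, 5.9; 2.50: 49.9, 45.9, 7.8; 4.00: 45.0, 42.5, 8.8

(each reading ± 1 percentage point)

- catalyst is single-handed; left-handed substrate and right-handed substrate are mirror images of each other, charged as a racemate, each of them at the stated concentration
- the earlier runs were read with a standard deviation of 1 percentage point

1. whether the excess of right-handed substrate over left-handed substrate among what is left of the two reaches 90% by 6.0 min (yes / no)
2. the highest excess of right-handed substrate over left-handed substrate among what is left of the two up to 6.0 min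

*What do the last readings show?* At 4.00 min the gap reads 5 points in the midnight run and 2.5 points in the noon run, against left-handed product of 7.8% and 8.8%. Pooled, they give 0.452, and this ratio, gap opened per unit of left-handed product, is the gap yield of this kinetic resolution, as read from these two scattered runs.

*Is that scatter?* Partly: four readings put a standard deviation of 0.120 on it, and one such step up, 0.572, stays below the one-step value of one.

*And the flask?* Scaling left-handed product with catalyst and time, I reckon 20.3% at 6.0 min.

*But noon had 1.45 times the catalyst of midnight and 1.13 times the product?* Yes, so this scaling may run high.

*The excess?* In the last readings of the two runs, the two substrates together lost 1.33 units of the charge per unit of left-handed product. Dividing the expected gap by what remains of the pair, my reckoning gives 12.6% at the end of the run, where this reckoning puts the top. That is below 90%, so my answer is no.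

The forecast says no and a top of 26%, within 15% to 40%, above my figure, holding that “selectivity is good but not perfect”.

The flask gives no and a top of 6.95%, below my 12.6%.

    partner + catalyst + left-handed substrate → catalyst + left-handed product (k = 96000 M⁻² min⁻¹)
    partner + catalyst + right-handed substrate → catalyst + right-handed product (k = 35000 M⁻² min⁻¹)
    left-handed substrate ⇌ right-handed substrate (k = 0.100 min⁻¹)
    partner + protic impurity → quenched reagent (k = 1.60 M⁻¹ min⁻¹)
    partner → decomposed reagent (k = 0.0260 min⁻¹)

In this flask the two substrates interconvert, and that step by itself has a relaxation half-life of 3.47 min, shorter than the 6.0 min of the run. Set on this flask's amounts at 6.00 min, the gap yield 0.452 turns 16.6% of left-handed product over a pair of 76.8% into a reckoned excess of 9.79%. In the neighbouring flask charged with 10 mM of partner, it turns 4.67% over a pair of 93.6% into a reckoned 2.25%, and that flask's top stands at 1.71%.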